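The tetramer is assembled from four benzylated monomers by three Friedel–Crafts unions; only the third unit from the top (unit Y, an epicatechin 8-linked above and 4-linked below) is made de novo. Its pyran ring C is cut at O1–C8a and C2–C3: a γ-benzyloxy-β-aryl allylboronate (OBn cis to CH2B) whose aryl group carries fluorine at the future C8a adds to 3,4-bis(benzyloxy)benzaldehyde under chiral phosphoric acid control, and the C2 alkoxide displaces fluoride in one pot. The step exploits the syn O1–C2/C3–O array of ring C and C8a being meta to both ring A oxygens (C5, C7). The exocyclic C4 methylene left behind is later excised to the C4 leaving group.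

Key step: step 6

Remark on the chemistry: read from the SMILES, the flavan units (called W, X, Y, Z from the top unit to the terminal unit with C4 = CH2) are W and Y = (2R,3R)-epicatechin units with 4β bonds, X and Z = (2S,3S)-ent-epicatechin units (X with a 4α bond); the linkages are W(4β→6)X, X(4α→8)Y and Y(4β→6)Z, every 2,3-relation is cis and every 3,4-relation trans. Both enantiomers of epicatechin are taken as commercial. TRIP = 3,3'-bis(2,4,6-triisopropylphenyl)-1,1'-binaphthyl-2,2'-diyl hydrogen phosphate; the (S) antipode is the one expected to direct Si-face attack. XyS = 2,6-dimethylphenylthio.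

**Step 1**
Reactants: 1 5-fluororesorcinol
Product: 2 1,3-bis(benzyloxy)-5-fluorobenzene
Conditions: BnBr (2.2 equiv), K2CO3, DMF, rt to 60 °C
Reagents that add atoms: benzyl bromide BrCc1ccccc1
Why: Williamson etherification of both phenols; the aryl fluoride is inert to carbonate.

**Step 2**
Reactants: 2 1,3-bis(benzyloxy)-5-fluorobenzene
Product: 3 1,5-bis(benzyloxy)-3-fluoro-2-iodobenzene
Conditions: NIS (1.05 equiv), CF3CO2H (10 mol %), MeCN, 0 °C to rt
Reagents that add atoms: N-iodosuccinimide O=C1CCC(=O)N1I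
Why: Electrophilic aromatic iodination should go para to one benzyloxy group and ortho to the small fluorine, not into the crowded position between the two benzyloxy groups.

**Step 3**
Reactants: 4 2-bromoacrolein diethyl acetal
Product: 5 2-bromoacrolein dibenzyl acetal
Conditions: BnOH (2.5 equiv), PPTS (5 mol %), toluene, 60 °C, reduced pressure (ethanol removed)
Reagents that add atoms: benzyl alcohol OCc1ccccc1
Why: Acid-catalysed transacetalisation driven by removal of ethanol; the benzyl group it installs becomes the hydrogenolysable O3 protecting group of unit Y.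

**Step 4**
Reactants: 3 1,5-bis(benzyloxy)-3-fluoro-2-iodobenzene; 5 2-bromoacrolein dibenzyl acetal
Product: 8 2-[2,4-bis(benzyloxy)-6-fluorophenyl]acrolein dibenzyl acetal, via arylmagnesium chloride 6 (not isolated), via arylzinc chloride 7 (not isolated)
Conditions: i-PrMgCl·LiCl, THF, −40 °C; ZnCl2, −40 to 0 °C; then 5, Pd2(dba)3 (2 mol %), SPhos (8 mol %), THF, 40 °C
Reagents that add atoms: none
Why: Iodine–magnesium exchange is selective for the C–I bond, the arylzinc is stable next to fluorine, and Negishi coupling with the alkenyl bromide (oxidative addition to zerovalent palladium) tolerates the acetal and the hindered nucleophile.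

**Step 5**
Reactants: 8 2-[2,4-bis(benzyloxy)-6-fluorophenyl]acrolein dibenzyl acetal
Product: 9 pinacol (E)-[3-(benzyloxy)-2-[2,4-bis(benzyloxy)-6-fluorophenyl]allyl]boronate (benzyloxy cis to CH2B)
Conditions: B2pin2 (1.2 equiv), CuCl (5 mol %), Xantphos (5 mol %), KOt-Bu (10 mol %), THF, 0 °C to rt
Reagents that add atoms: bis(pinacolato)diboron CC1(C)OB(OC1(C)C)B1OC(C)(C)C(C)(C)O1
Why: Copper-catalysed borylative SN2' substitution of an allylic acetal: the copper boryl adds with boron on CH2 and copper on the benzylic carbon, and β-alkoxide elimination should leave the remaining benzyloxy group turned away from the bulky aryl group, that is cis to CH2B.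

**Step 6**
Reactants: 9 pinacol (E)-[3-(benzyloxy)-2-[2,4-bis(benzyloxy)-6-fluorophenyl]allyl]boronate; 10 3,4-bis(benzyloxy)benzaldehyde
Product: 13 (2R,3R)-3,5,7-tris(benzyloxy)-2-[3,4-bis(benzyloxy)phenyl]-4-methylidenechromane, via syn-homoallylic pinacol borate 11 (not isolated), via potassium alkoxide 12 (not isolated)
Conditions: (S)-TRIP (5 mol %), 4 Å molecular sieves, toluene, −30 °C; then THF, KOt-Bu (2.5 equiv), 18-crown-6, 0 to 45 °C
Reagents that add atoms: none
Why: The phosphoric acid activates boronate 9 and the aldehyde in a closed chair transition state in which the γ-carbon (future C3) attacks the Si face of the aldehyde carbon (future C2) to give borate 11; KOt-Bu then frees alkoxide 12, whose oxygen (future O1) adds to the fluorine-bearing carbon (future C8a) and expels fluoride by addition–elimination. The closest known reaction types are the chiral phosphoric acid catalysed γ-alkoxyallylboration of aldehydes and the alkoxide/fluoroarene SNAr pyran closure used for cis-flavan-3-ols. The one ring formed, pyran ring C, closes as a six-membered intramolecular SNAr (formally 6-exo-trig at C8a). C2 is set by the catalyst (Si-face attack gives 2R) and C3 by the cis relation of OBn and CH2B in the chair (syn adduct, 3R); ring closure does not touch the C2–O bond, so the syn adduct becomes the 2,3-cis flavan. The step needs syn and facial selectivity and arylation of the C2 oxygen only: the single fluorine is meta to both benzyloxy groups (activated, no regiochemical choice), O3 is capped as a benzyl ether so no five-membered closure can compete, and the absence of a carbonyl group leaves nothing to epimerise or to revert under base.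

**Step 7**
Reactants: 13 (2R,3R)-3,5,7-tris(benzyloxy)-2-[3,4-bis(benzyloxy)phenyl]-4-methylidenechromane
Product: 15 4α-hydroxy-3,5,7,3',4'-penta-O-benzylepicatechin (2,3-cis-3,4-cis expected), via 2,3-cis-flavan-4-one 14 (not isolated)
Conditions: O3 (1 equiv), CH2Cl2/MeOH, −78 °C; then NaBH4, −78 to 0 °C
Reagents that add atoms: ozone [O-][O+]=O
Why: Ozonolysis excises the temporary methylene carbon and the α-benzyloxy ketone is reduced in the flask before C3 can epimerise; hydride should enter anti to the 2-aryl and 3-benzyloxy groups, and the C4 configuration is erased later on ionisation.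

**Step 8**
Reactants: 15 4α-hydroxy-3,5,7,3',4'-penta-O-benzylepicatechin
Product: 16 4α-acetoxy-3,5,7,3',4'-penta-O-benzylepicatechin
Conditions: Ac2O, pyridine, DMAP (cat.), CH2Cl2, 0 °C to rt
Reagents that add atoms: acetic anhydride CC(=O)OC(C)=O
Why: Acylation gives an oxygen leaving group at C4 that should survive thiophilic activation and removes the nucleophilic hydroxyl.

**Step 9**
Reactants: 17 (+)-epicatechin (2S,3S)
Product: 18 3,5,7,3',4'-penta-O-benzyl-ent-epicatechin
Conditions: NaH, BnBr, n-Bu4NI (cat.), DMF, −10 °C to rt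
Reagents that add atoms: benzyl bromide BrCc1ccccc1
Why: Exhaustive Williamson benzylation of four phenols and the C3 hydroxyl; cold conditions and fast O-alkylation should leave C2 untouched.

**Step 10**
Reactants: 18 3,5,7,3',4'-penta-O-benzyl-ent-epicatechin
Product: 19 8-bromo-3,5,7,3',4'-penta-O-benzyl-ent-epicatechin
Conditions: NBS (1.0 equiv), CH2Cl2, −78 to 0 °C
Reagents that add atoms: N-bromosuccinimide O=C1CCC(=O)N1Br
Why: Electrophilic bromination should take the most accessible nucleophilic position C8 of ring A, which caps C8 and leaves C6 as the only site for later C–C bond formation.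

**Step 11**
Reactants: 19 8-bromo-3,5,7,3',4'-penta-O-benzyl-ent-epicatechin
Product: 20 8-bromo-4α-(2-ethoxyethoxy)-3,5,7,3',4'-penta-O-benzyl-ent-epicatechin
Conditions: DDQ (2 equiv), 2-ethoxyethanol (5 equiv), CH2Cl2, rt
Reagents that add atoms: 2-ethoxyethanol CCOCCO
Why: Benzylic oxidation by hydride abstraction at C4 (cation stabilised by the ring A oxygens) and capture by the alcohol trans to the 3-benzyloxy group.

**Step 12**
Reactants: 20 8-bromo-4α-(2-ethoxyethoxy)-3,5,7,3',4'-penta-O-benzyl-ent-epicatechin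
Product: 21 8-bromo-4α-(2,6-dimethylphenylthio)-3,5,7,3',4'-penta-O-benzyl-ent-epicatechin
Conditions: 2,6-Me2C6H3SH (3 equiv), BF3·OEt2, CH2Cl2, −78 to −30 °C
Reagents that add atoms: 2,6-dimethylbenzenethiol Cc1cccc(C)c1S
Why: Lewis acid ionisation of the C4 ether and capture of the cation by the thiol anti to the 3-benzyloxy group gives a sulfur leaving group that is inert to hard Lewis acids.

**Step 13**
Reactants: 22 (−)-epicatechin (2R,3R)
Product: 23 3,5,7,3',4'-penta-O-benzylepicatechin
Conditions: NaH, BnBr, n-Bu4NI (cat.), DMF, −10 °C to rt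
Reagents that add atoms: benzyl bromide BrCc1ccccc1
Why: Exhaustive Williamson benzylation as in step 9.

**Step 14**
Reactants: 23 3,5,7,3',4'-penta-O-benzylepicatechin
Product: 24 4β-(2-ethoxyethoxy)-3,5,7,3',4'-penta-O-benzylepicatechin
Conditions: DDQ (2 equiv), 2-ethoxyethanol (5 equiv), CH2Cl2, rt
Reagents that add atoms: 2-ethoxyethanol CCOCCO
Why: Benzylic oxidation at C4 as in step 11, done before bromination because the unbrominated ring A is the better hydride donor.

**Step 15**
Reactants: 24 4β-(2-ethoxyethoxy)-3,5,7,3',4'-penta-O-benzylepicatechin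
Product: 25 6,8-dibromo-4β-(2-ethoxyethoxy)-3,5,7,3',4'-penta-O-benzylepicatechin
Conditions: NBS (2.1 equiv), CH2Cl2, 0 °C
Reagents that add atoms: N-bromosuccinimide O=C1CCC(=O)N1Br
Why: Double electrophilic bromination of ring A blocks C6 and C8, so unit W can act only as an electrophile; the acid-free conditions spare the C4 ether.

**Step 16**
Reactants: 25 6,8-dibromo-4β-(2-ethoxyethoxy)-3,5,7,3',4'-penta-O-benzylepicatechin; 21 8-bromo-4α-(2,6-dimethylphenylthio)-3,5,7,3',4'-penta-O-benzyl-ent-epicatechin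
Product: 26 protected dimer W(4β→6)X carrying the 4α-XyS group on unit X
Conditions: BF3·OEt2, CH2Cl2, −78 to −40 °C
Reagents that add atoms: none
Why: Friedel–Crafts alkylation in which the hard Lewis acid ionises only the C4 ether of 25; C6 is the only free position of 21 and attacks the C4 cation anti to the 3-benzyloxy and 2-aryl groups, which sets 4β.

**Step 17**
Reactants: 26 protected dimer W(4β→6)X with 4α-XyS group; 16 4α-acetoxy-3,5,7,3',4'-penta-O-benzylepicatechin
Product: 27 protected trimer W(4β→6)X(4α→8)Y carrying the 4-acetoxy group on unit Y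
Conditions: NIS (1.3 equiv), 16 (2.5 equiv), 4 Å molecular sieves, CH2Cl2, −78 to −30 °C
Reagents that add atoms: none
Why: Thiophilic activation of the thioether gives the C4 cation of unit X, which C8 of 16 (more accessible than C6) attacks anti to the 3-benzyloxy group (4α in the ent series); this orthogonal Friedel–Crafts union leaves the acetate intact.

**Step 18**
Reactants: 27 protected trimer with 4-acetoxy group on unit Y; 19 8-bromo-3,5,7,3',4'-penta-O-benzyl-ent-epicatechin
Product: 28 protected tetramer (twenty benzyl ethers and four aryl bromides)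
Conditions: BF3·OEt2, 19 (3 equiv), CH2Cl2, −78 to −40 °C
Reagents that add atoms: none
Why: Friedel–Crafts alkylation: BF3 ionises the C4 acetate of unit Y and the only free position of 19, C6, attacks from the β face anti to the cis 2-aryl and 3-benzyloxy groups, giving the 3,4-trans 4β→6 bond.

**Step 19**
Reactants: 28 protected tetramer
Product: 29 target tetramer CNP0120618.2
Conditions: H2 (1 atm), Pd(OH)2/C, Et3N, THF/MeOH/H2O, rt
Reagents that add atoms: none
Why: Global hydrogenolysis cleaves all benzyl ethers and the four aryl C–Br bonds (Et3N takes up HBr); the interflavan C–C bonds and the stereocentres are not affected.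

**Compound list**
1 | 5-fluororesorcinol | Oc1cc(O)cc(F)c1 | starting material
2 | 1,3-bis(benzyloxy)-5-fluorobenzene | Fc1cc(OCc2ccccc2)cc(OCc2ccccc2)c1 | intermediate
3 | 1,5-bis(benzyloxy)-3-fluoro-2-iodobenzene | Fc1cc(OCc2ccccc2)cc(OCc2ccccc2)c1I | intermediate
4 | 2-bromoacrolein diethyl acetal | C=C(Br)C(OCC)OCC | starting material
5 | 2-bromoacrolein dibenzyl acetal | C=C(Br)C(OCc1ccccc1)OCc1ccccc1 | intermediate
6 | [2,4-bis(benzyloxy)-6-fluorophenyl]magnesium chloride | Cl[Mg]c1c(F)cc(OCc2ccccc2)cc1OCc1ccccc1 | intermediate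
7 | [2,4-bis(benzyloxy)-6-fluorophenyl]zinc chloride | Cl[Zn]c1c(F)cc(OCc2ccccc2)cc1OCc1ccccc1 | intermediate
8 | 2-[2,4-bis(benzyloxy)-6-fluorophenyl]acrolein dibenzyl acetal | C=C(c1c(F)cc(OCc2ccccc2)cc1OCc1ccccc1)C(OCc1ccccc1)OCc1ccccc1 | intermediate
9 | pinacol (E)-[3-(benzyloxy)-2-[2,4-bis(benzyloxy)-6-fluorophenyl]allyl]boronate (OBn cis to CH2B) | CC1(C)OB(C/C(=C\OCc2ccccc2)c2c(F)cc(OCc3ccccc3)cc2OCc2ccccc2)OC1(C)C | intermediate
10 | 3,4-bis(benzyloxy)benzaldehyde | O=Cc1ccc(OCc2ccccc2)c(OCc2ccccc2)c1 | starting material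
11 | pinacol borate of (1R,2R)-2-(benzyloxy)-1-[3,4-bis(benzyloxy)phenyl]-3-[2,4-bis(benzyloxy)-6-fluorophenyl]but-3-en-1-ol | CC1(C)OB(O[C@H](c2ccc(OCc3ccccc3)c(OCc3ccccc3)c2)[C@H](OCc2ccccc2)C(=C)c2c(F)cc(OCc3ccccc3)cc2OCc2ccccc2)OC1(C)C | intermediate
12 | potassium (1R,2R)-2-(benzyloxy)-1-[3,4-bis(benzyloxy)phenyl]-3-[2,4-bis(benzyloxy)-6-fluorophenyl]but-3-en-1-olate | [K+].[O-][C@H](c1ccc(OCc2ccccc2)c(OCc2ccccc2)c1)[C@H](OCc1ccccc1)C(=C)c1c(F)cc(OCc2ccccc2)cc1OCc1ccccc1 | intermediate
13 | (2R,3R)-3,5,7-tris(benzyloxy)-2-[3,4-bis(benzyloxy)phenyl]-4-methylidenechromane | c1ccccc1COc1cc(OCc2ccccc2)c2c(c1)O[C@H](c1ccc(OCc3ccccc3)c(OCc3ccccc3)c1)[C@H](OCc1ccccc1)C2=C | intermediate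
14 | (2R,3S)-3,5,7-tris(benzyloxy)-2-[3,4-bis(benzyloxy)phenyl]chroman-4-one (2,3-cis) | c1ccccc1COc1cc(OCc2ccccc2)c2c(c1)O[C@H](c1ccc(OCc3ccccc3)c(OCc3ccccc3)c1)[C@H](OCc1ccccc1)C2=O | intermediate
15 | 4α-hydroxy-3,5,7,3',4'-penta-O-benzylepicatechin | c1ccccc1COc1cc(OCc2ccccc2)c2c(c1)O[C@H](c1ccc(OCc3ccccc3)c(OCc3ccccc3)c1)[C@H](OCc1ccccc1)[C@@H]2O | intermediate
16 | 4α-acetoxy-3,5,7,3',4'-penta-O-benzylepicatechin | c1ccccc1COc1cc(OCc2ccccc2)c2c(c1)O[C@H](c1ccc(OCc3ccccc3)c(OCc3ccccc3)c1)[C@H](OCc1ccccc1)[C@@H]2OC(C)=O | intermediate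
17 | (+)-epicatechin (2S,3S) | Oc1cc(O)c2c(c1)O[C@@H](c1ccc(O)c(O)c1)[C@@H](O)C2 | starting material
18 | 3,5,7,3',4'-penta-O-benzyl-ent-epicatechin | c1ccccc1COc1cc(OCc2ccccc2)c2c(c1)O[C@@H](c1ccc(OCc3ccccc3)c(OCc3ccccc3)c1)[C@@H](OCc1ccccc1)C2 | intermediate
19 | 8-bromo-3,5,7,3',4'-penta-O-benzyl-ent-epicatechin | c1ccccc1COc1cc(OCc2ccccc2)c2c(c1Br)O[C@@H](c1ccc(OCc3ccccc3)c(OCc3ccccc3)c1)[C@@H](OCc1ccccc1)C2 | intermediate
20 | 8-bromo-4α-(2-ethoxyethoxy)-3,5,7,3',4'-penta-O-benzyl-ent-epicatechin | c1ccccc1COc1cc(OCc2ccccc2)c2c(c1Br)O[C@@H](c1ccc(OCc3ccccc3)c(OCc3ccccc3)c1)[C@@H](OCc1ccccc1)[C@@H]2OCCOCC | intermediate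
21 | 8-bromo-4α-(2,6-dimethylphenylthio)-3,5,7,3',4'-penta-O-benzyl-ent-epicatechin | c1ccccc1COc1cc(OCc2ccccc2)c2c(c1Br)O[C@@H](c1ccc(OCc3ccccc3)c(OCc3ccccc3)c1)[C@@H](OCc1ccccc1)[C@@H]2Sc1c(C)cccc1C | intermediate
22 | (−)-epicatechin (2R,3R) | Oc1cc(O)c2c(c1)O[C@H](c1ccc(O)c(O)c1)[C@H](O)C2 | starting material
23 | 3,5,7,3',4'-penta-O-benzylepicatechin | c1ccccc1COc1cc(OCc2ccccc2)c2c(c1)O[C@H](c1ccc(OCc3ccccc3)c(OCc3ccccc3)c1)[C@H](OCc1ccccc1)C2 | intermediate
24 | 4β-(2-ethoxyethoxy)-3,5,7,3',4'-penta-O-benzylepicatechin | c1ccccc1COc1cc(OCc2ccccc2)c2c(c1)O[C@H](c1ccc(OCc3ccccc3)c(OCc3ccccc3)c1)[C@H](OCc1ccccc1)[C@H]2OCCOCC | intermediate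
25 | 6,8-dibromo-4β-(2-ethoxyethoxy)-3,5,7,3',4'-penta-O-benzylepicatechin | c1ccccc1COc1c(Br)c(OCc2ccccc2)c2c(c1Br)O[C@H](c1ccc(OCc3ccccc3)c(OCc3ccccc3)c1)[C@H](OCc1ccccc1)[C@H]2OCCOCC | intermediate
26 | protected dimer W(4β→6)X with 4α-XyS on unit X | c1ccccc1COc1c(Br)c(OCc2ccccc2)c2c(c1Br)O[C@H](c1ccc(OCc3ccccc3)c(OCc3ccccc3)c1)[C@H](OCc1ccccc1)[C@H]2c1c(OCc2ccccc2)c(Br)c2c(c1OCc1ccccc1)[C@@H](Sc1c(C)cccc1C)[C@H](OCc1ccccc1)[C@H](c1ccc(OCc3ccccc3)c(OCc3ccccc3)c1)O2 | intermediate
27 | protected trimer W(4β→6)X(4α→8)Y with 4α-acetoxy on unit Y | c1ccccc1COc1c(Br)c(OCc2ccccc2)c2c(c1Br)O[C@H](c1ccc(OCc3ccccc3)c(OCc3ccccc3)c1)[C@H](OCc1ccccc1)[C@H]2c1c(OCc2ccccc2)c(Br)c2c(c1OCc1ccccc1)[C@@H](c1c(OCc3ccccc3)cc(OCc3ccccc3)c3c1O[C@H](c1ccc(OCc4ccccc4)c(OCc4ccccc4)c1)[C@H](OCc1ccccc1)[C@@H]3OC(C)=O)[C@H](OCc1ccccc1)[C@H](c1ccc(OCc3ccccc3)c(OCc3ccccc3)c1)O2 | intermediate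
28 | protected tetramer W(4β→6)X(4α→8)Y(4β→6)Z | c1ccccc1COc1c(Br)c(OCc2ccccc2)c2c(c1Br)O[C@H](c1ccc(OCc3ccccc3)c(OCc3ccccc3)c1)[C@H](OCc1ccccc1)[C@H]2c1c(OCc2ccccc2)c(Br)c2c(c1OCc1ccccc1)[C@@H](c1c(OCc3ccccc3)cc(OCc3ccccc3)c3c1O[C@H](c1ccc(OCc4ccccc4)c(OCc4ccccc4)c1)[C@H](OCc1ccccc1)[C@H]3c1c(OCc4ccccc4)c(Br)c3c(c1OCc1ccccc1)C[C@H](OCc1ccccc1)[C@H](c1ccc(OCc4ccccc4)c(OCc4ccccc4)c1)O3)[C@H](OCc1ccccc1)[C@H](c1ccc(OCc3ccccc3)c(OCc3ccccc3)c1)O2 | intermediate
29 | CNP0120618.2 | Oc1cc(O)c2c(c1)O[C@H](c1ccc(O)c(O)c1)[C@H](O)[C@H]2c1c(O)cc2c(c1O)[C@@H](c1c(O)cc(O)c3c1O[C@H](c1ccc(O)c(O)c1)[C@H](O)[C@H]3c1c(O)cc3c(c1O)C[C@H](O)[C@H](c1ccc(O)c(O)c1)O3)[C@H](O)[C@H](c1ccc(O)c(O)c1)O2 | target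

Total step count: 19. Longest linear sequence: 10 steps (steps 1, 2, 4, 5, 6, 7, 8, 17, 18, 19).

**Steps most likely to fail**

Step 6. The allyl transfer may lose facial or syn selectivity with the bulky β-aryl group, and the pinacol borate may release the alkoxide too slowly, so that base-induced migration of the exocyclic double bond competes with fluoride displacement. The fallback replaces catalyst control by reagent control. It sets out from 9, which is transesterified with diethanolamine to the crystalline diethanolamine boronate F1. Exchange with (R,R)-diisopropyl tartrate in ether/brine gives the tartrate allylboronate F2, expected to direct the same Si-face attack. Tartrate-controlled allylboration of 10 (toluene, 4 Å molecular sieves, −78 °C), followed in the same flask by KOt-Bu and 18-crown-6, rejoins the route at 13.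

Step 5. Borylcupration may be slow on the hindered 1,1-disubstituted alkene, and β-alkoxide elimination may proceed through both rotamers, scrambling the enol ether geometry on which the syn selectivity of step 6 depends. The fallback moves the geometry-determining event to a π-allyl palladium intermediate. It sets out from 8, which with acetyl chloride and catalytic ZnCl2 gives the racemic α-chloro ether F3. Borylation with B2pin2 and Pd2(dba)3 in toluene at 50 °C passes through the 2-aryl π-allyl complex, in which the benzyloxy group should avoid the central aryl group, and boron enters at the CH2 terminus. The route is rejoined at 9.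

Step 7. Ozone may attack the benzyl ethers or the electron-rich rings, and ketone 14 may epimerise at C3 or open by retro-oxa-Michael reaction before it is reduced. The fallback avoids ozone and basic hydride. It sets out from 13: dihydroxylation with catalytic OsO4 and N-methylmorpholine N-oxide from the face anti to the 2-aryl and 3-benzyloxy groups gives diol F4. Cleavage with NaIO4 gives 14, and Luche reduction (NaBH4, CeCl3·7H2O, MeOH, −78 °C) rejoins the route at 15.

**Further compounds**
F1 | step 6 | diethanolamine adduct of (E)-[3-(benzyloxy)-2-[2,4-bis(benzyloxy)-6-fluorophenyl]allyl]boronic acid | [B-]12(OCC[NH+]1CCO2)C/C(=C\OCc1ccccc1)c1c(F)cc(OCc2ccccc2)cc1OCc1ccccc1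
F2 | step 6 | (R,R)-diisopropyl tartrate (E)-[3-(benzyloxy)-2-[2,4-bis(benzyloxy)-6-fluorophenyl]allyl]boronate | CC(C)OC(=O)[C@@H]1OB(C/C(=C\OCc2ccccc2)c2c(F)cc(OCc3ccccc3)cc2OCc2ccccc2)O[C@H]1C(=O)OC(C)C
F3 | step 5 | racemic 1-(benzyloxy)-1-chloro-2-[2,4-bis(benzyloxy)-6-fluorophenyl]prop-2-ene | C=C(c1c(F)cc(OCc2ccccc2)cc1OCc1ccccc1)C(Cl)OCc1ccccc1
F4 | step 7 | 4β-hydroxy-4α-(hydroxymethyl)-3,5,7,3',4'-penta-O-benzylepicatechin | c1ccccc1COc1cc(OCc2ccccc2)c2c(c1)O[C@H](c1ccc(OCc3ccccc3)c(OCc3ccccc3)c1)[C@H](OCc1ccccc1)[C@]2(O)CO
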